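**Retrosynthetic overview**
- The last step is a global BCl3 de-isopropylation of tri-O-isopropyl michellamine F.
- Key disconnection: both isoquinoline–naphthalene (5,8') axes are cut, giving a free 6',6''-linked binaphthol core and two different 5-iodoisoquinolines. Forward, each axis is made by a photostimulated SRN1 coupling (aryl radical + naphthoxide); the 6',6'' bond blocks the ortho positions, so only the para C–H can react.
- Both iodoisoquinolines come from one (R)-5-iodo-6,8-diisopropoxy-3,4-dihydroisoquinoline. The iodine is put on the arene while its two ortho positions are still equivalent, before Bischler–Napieralski closure. The arene comes from resorcinol and the stereocentre from (R)-2-methylaziridine.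
- The core comes from ortho–ortho oxidative homodimerisation (two molecules) of a para-triflyloxy naphthol, made from 7-methyljuglone (Diels–Alder of benzoquinone with the silyl dienolate of methyl 3-methylbut-2-enoate).
- Ring order: N-heterocycle onto the resorcinol ring; second naphthalene ring by Diels–Alder; then the 6',6'' bond; the two 5,8' axes last.

Assumption: the SMILES fixes only the three carbon stereocentres (1R,3R in the tetrahydro half, 3R in the dihydro half) and not the two hindered biaryl axes, so the axes are not controlled and atropisomers are separated by HPLC at the end; (R)-2-methylaziridine is taken as commercial.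

This route has not been run; steps 17 and 18 are proposed extensions of known chemistry.

**Route**

Step 1
Reactants: 1 resorcinol
Product: 2 1,3-diisopropoxybenzene
Conditions: 2-bromopropane (excess), K2CO3, DMF, 80 °C
Reagents that add atoms: 2-bromopropane, CC(C)Br (two incorporated)
Why: Williamson etherification of both phenols; isopropyl ethers survive Grignard, POCl3, hydride and base, and BCl3 later removes them without touching methyl ethers.

Step 2
Reactants: 2
Product: 3 1-bromo-3,5-diisopropoxybenzene
Conditions: [Ir(OMe)(cod)]2 (cat.), dtbpy, B2pin2, THF, 80 °C; then CuBr2, MeOH/H2O, 80 °C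
Reagents that add atoms: copper(II) bromide, Br[Cu]Br
Why: Sterically controlled Ir-catalysed C–H borylation goes only to C5 (meta to both alkoxy groups), and the boronate is converted to the bromide in the same pot (borylation/halogenation).

Step 3
Reactants: 4 (R)-2-methylaziridine
Product: 5 tert-butyl (R)-2-methylaziridine-1-carboxylate
Conditions: Boc2O, Et3N, CH2Cl2, 0 °C
Reagents that add atoms: di-tert-butyl dicarbonate, CC(C)(C)OC(=O)OC(=O)OC(C)(C)C
Why: N-acylation activates the aziridine for ring opening; the stereocentre is not touched.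

Step 4
Reactants: 3 1-bromo-3,5-diisopropoxybenzene; 5 tert-butyl (R)-2-methylaziridine-1-carboxylate
Product: 6 tert-butyl (R)-[1-(3,5-diisopropoxyphenyl)propan-2-yl]carbamate
Conditions: Mg, THF (ArMgBr); CuBr·SMe2 (10 mol %), 5, THF, −30 → 0 °C
Reagents that add atoms: none
Why: Cu-catalysed SN2 opening of the activated aziridine at the unsubstituted CH2 carries the (R) centre of 4 through unchanged; it becomes C3 of both isoquinoline halves.

Step 5
Reactants: 6
Product: 7 (R)-N-[1-(2-iodo-3,5-diisopropoxyphenyl)propan-2-yl]acetamide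
Conditions: NIS, MeCN, 0 °C; then 4 M HCl/dioxane; concentrate; Ac2O, Et3N, CH2Cl2
Reagents that add atoms: N-iodosuccinimide, O=C1CCC(=O)N1I; acetic anhydride, CC(=O)OC(C)=O
Why: Electrophilic aromatic iodination on a ring whose two ortho-to-chain positions are equivalent (the site between the two alkoxy groups is less reactive) fixes the future C5 unambiguously; Boc removal and N-acetylation follow in the same pot.

Step 6
Reactants: 7
Product: 8 (R)-5-iodo-6,8-diisopropoxy-1,3-dimethyl-3,4-dihydroisoquinoline
Conditions: POCl3, 2,4,6-collidine, MeCN, reflux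
Reagents that add atoms: none
Why: Bischler–Napieralski cyclodehydration can only close at the one free position ortho to the chain (para to one OiPr, ortho to the other), so iodine ends at C5; C3 is not involved.

Step 7
Reactants: 8
Product: 9 (1R,3R)-5-iodo-6,8-diisopropoxy-1,3-dimethyl-1,2,3,4-tetrahydroisoquinoline (trans)
Conditions: LiAlH4, AlMe3, THF, −78 → −40 °C
Reagents that add atoms: none
Why: Hydride reduction of the AlMe3-complexed cyclic imine is trans-selective for 1,3-dimethyl-dihydroisoquinolines, so the existing 3R centre sets C1 as R; low temperature spares the aryl iodide.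

Step 8
Reactants: 8
Product: 10 (R)-5-iodo-1,3-dimethyl-3,4-dihydroisoquinoline-6,8-diol
Conditions: BCl3 (excess), CH2Cl2, −78 → 0 °C; MeOH
Reagents that add atoms: none
Why: Lewis-acid cleavage of both secondary-alkyl aryl ethers.

Step 9
Reactants: 10
Product: 11 (R)-5-iodo-6-isopropoxy-1,3-dimethyl-3,4-dihydroisoquinolin-8-ol
Conditions: 2-iodopropane (1.1 equiv), K2CO3 (1.0 equiv), DMF, rt
Reagents that add atoms: 2-iodopropane, CC(C)I
Why: Regioselective Williamson alkylation: with one equivalent of base the more acidic 6-OH (para to C=N, ortho to iodine) is ionised and alkylated, while the 8-OH is shielded by the peri C1-methyl.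

Step 10
Reactants: 11
Product: 12 (R)-5-iodo-6-isopropoxy-8-methoxy-1,3-dimethyl-3,4-dihydroisoquinoline
Conditions: TMSCHN2, i-Pr2NEt, MeOH/MeCN, rt
Reagents that add atoms: trimethylsilyldiazomethane, C[Si](C)(C)C=[N+]=[N-]
Why: Diazoalkane O-methylation of the remaining phenol avoids the N-quaternisation of the imine that MeI could cause.

Step 11
Reactants: 13 methyl 3-methylbut-2-enoate
Product: 14 1-methoxy-3-methyl-1-(trimethylsilyloxy)buta-1,3-diene
Conditions: LDA, THF, −78 °C; TMSCl
Reagents that add atoms: chlorotrimethylsilane, C[Si](C)(C)Cl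
Why: γ-Deprotonation and O-silylation give the vinylketene acetal (Brassard-type diene).

Step 12
Reactants: 14 1-methoxy-3-methyl-1-(trimethylsilyloxy)buta-1,3-diene; 15 1,4-benzoquinone (2.5 equiv; one molecule is incorporated, the rest is oxidant)
Product: 16 5-hydroxy-7-methylnaphthalene-1,4-dione (7-methyljuglone)
Conditions: CH2Cl2, −40 °C → rt; then SiO2/1 M HCl, air
Reagents that add atoms: none
Why: Diels–Alder cycloaddition, loss of MeOH and silyl group, then oxidation by the excess quinone aromatises the new ring with OH from the acetal carbon and Me at C7; the symmetric dienophile removes any regiochemical question.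

Step 13
Reactants: 16
Product: 17 5-methoxy-7-methylnaphthalene-1,4-dione
Conditions: MeI, Ag2O, CHCl3, rt, dark
Reagents that add atoms: iodomethane, CI
Why: Ag2O-promoted O-methylation of the chelated peri-hydroxyl, standard for juglones.

Step 14
Reactants: 17
Product: 18 4-hydroxy-5-methoxy-7-methylnaphthalen-1-yl trifluoromethanesulfonate
Conditions: Na2S2O4, EtOAc/H2O; then Tf2O (1.0 equiv), 2,6-lutidine, CH2Cl2, −78 °C (under Ar)
Reagents that add atoms: triflic anhydride, O=S(=O)(OS(=O)(=O)C(F)(F)F)C(F)(F)F
Why: Quinone reduction, then selective sulfonylation of the unhindered 1-OH (the 4-OH is H-bonded to and shielded by the peri 5-OMe); the triflate blocks the para position for step 15 and is the handle for removing this oxygen.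

Step 15
Reactants: 18 4-hydroxy-5-methoxy-7-methylnaphthalen-1-yl trifluoromethanesulfonate (first molecule); 18 4-hydroxy-5-methoxy-7-methylnaphthalen-1-yl trifluoromethanesulfonate (second molecule; homodimerisation, 2 × 18 → 19 with loss of 2 H)
Product: 19 1,1'-dihydroxy-8,8'-dimethoxy-6,6'-dimethyl-[2,2'-binaphthalene]-4,4'-diyl bis(trifluoromethanesulfonate)
Conditions: Ag2O (excess), Et3N (cat.), CHCl3, rt; then aq. Na2S2O4
Reagents that add atoms: none
Why: Oxidative phenol coupling: two naphthoxyl radicals from two molecules of 18 can only dimerise productively through C2 because C4 is blocked, giving the 6',6'' bond; any over-oxidised diphenoquinone is reduced back in the work-up.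

Step 16
Reactants: 19
Product: 20 8,8'-dimethoxy-6,6'-dimethyl-[2,2'-binaphthalene]-1,1'-diol
Conditions: Pd(OAc)2, dppf, HCO2H, Et3N, DMF, 80 °C
Reagents that add atoms: none
Why: Pd-catalysed formate reduction of aryl triflates removes both para oxygens and tolerates the free naphthols.

Step 17
Reactants: 20 8,8'-dimethoxy-6,6'-dimethyl-[2,2'-binaphthalene]-1,1'-diol (3 equiv, excess recovered); 12 (R)-5-iodo-6-isopropoxy-8-methoxy-1,3-dimethyl-3,4-dihydroisoquinoline
Product: 21 4-[(3R)-6-isopropoxy-8-methoxy-1,3-dimethyl-3,4-dihydroisoquinolin-5-yl]-8,8'-dimethoxy-6,6'-dimethyl-[2,2'-binaphthalene]-1,1'-diol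
Conditions: KOtBu (2.0 equiv per 20), liq. NH3, −33 °C; 12, hν (350 nm), degassed
Reagents that add atoms: none
Why: Proposed new method: photostimulated SRN1 — electron transfer from the excited naphthoxide to 12 and loss of iodide give the C5 aryl σ-radical, which adds to the naphthoxide at C4 (the only high-HOMO carbon left, C2 being blocked); the resulting radical anion passes its electron to the next molecule of 12 (chain). The closest known reaction is the photostimulated C-arylation of 1- and 2-naphthoxide ions by hindered aryl iodides such as 1-iodo-2-methoxynaphthalene; exactly stoichiometric base leaves the imine alone, excess 20 keeps the reaction at mono-arylation, and the new axis forms as an atropisomer mixture.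

Step 18
Reactants: 21 mono-(dihydroisoquinolinyl) binaphthol; 9 (1R,3R)-5-iodo-6,8-diisopropoxy-1,3-dimethyl-1,2,3,4-tetrahydroisoquinoline (1.5–2 equiv)
Product: 22 4-[(3R)-6-isopropoxy-8-methoxy-1,3-dimethyl-3,4-dihydroisoquinolin-5-yl]-4'-[(1R,3R)-6,8-diisopropoxy-1,3-dimethyl-1,2,3,4-tetrahydroisoquinolin-5-yl]-8,8'-dimethoxy-6,6'-dimethyl-[2,2'-binaphthalene]-1,1'-diol (tri-O-isopropyl michellamine F)
Conditions: KOtBu (2.0 equiv), liq. NH3, −33 °C; 9, hν (350 nm), degassed
Reagents that add atoms: none
Why: Proposed new method: the same SRN1 chain as step 17 — the aryl radical from 9 can only couple at C4 of the second naphthoxide ring, the one nucleophilic carbon left in the dianion of 21; the closest known reaction is again naphthoxide C-arylation by aryl iodides in ammonia, which tolerates the free secondary amine.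

Step 19
Reactants: 22
Product: 23 michellamine F
Conditions: BCl3 (excess), CH2Cl2, −78 → 0 °C; MeOH; HPLC
Reagents that add atoms: none
Why: BCl3 cleaves the three isopropyl ethers selectively over the four methyl ethers (Lewis-acid dealkylation) and leaves the imine, amine and all stereocentres untouched.

**Compound list**

1 | resorcinol | Oc1cccc(O)c1 | starting material
2 | 1,3-diisopropoxybenzene | CC(C)Oc1cccc(OC(C)C)c1 | intermediate
3 | 1-bromo-3,5-diisopropoxybenzene | CC(C)Oc1cc(Br)cc(OC(C)C)c1 | intermediate
4 | (R)-2-methylaziridine | C[C@@H]1CN1 | starting material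
5 | tert-butyl (R)-2-methylaziridine-1-carboxylate | C[C@@H]1CN1C(=O)OC(C)(C)C | intermediate
6 | tert-butyl (R)-[1-(3,5-diisopropoxyphenyl)propan-2-yl]carbamate | C[C@H](Cc1cc(OC(C)C)cc(OC(C)C)c1)NC(=O)OC(C)(C)C | intermediate
7 | (R)-N-[1-(2-iodo-3,5-diisopropoxyphenyl)propan-2-yl]acetamide | C[C@H](Cc1cc(OC(C)C)cc(OC(C)C)c1I)NC(C)=O | intermediate
8 | (R)-5-iodo-6,8-diisopropoxy-1,3-dimethyl-3,4-dihydroisoquinoline | CC1=N[C@H](C)Cc2c(I)c(OC(C)C)cc(OC(C)C)c12 | intermediate
9 | (1R,3R)-5-iodo-6,8-diisopropoxy-1,3-dimethyl-1,2,3,4-tetrahydroisoquinoline | C[C@H]1N[C@H](C)Cc2c(I)c(OC(C)C)cc(OC(C)C)c12 | intermediate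
10 | (R)-5-iodo-1,3-dimethyl-3,4-dihydroisoquinoline-6,8-diol | CC1=N[C@H](C)Cc2c(I)c(O)cc(O)c12 | intermediate
11 | (R)-5-iodo-6-isopropoxy-1,3-dimethyl-3,4-dihydroisoquinolin-8-ol | CC1=N[C@H](C)Cc2c(I)c(OC(C)C)cc(O)c12 | intermediate
12 | (R)-5-iodo-6-isopropoxy-8-methoxy-1,3-dimethyl-3,4-dihydroisoquinoline | CC1=N[C@H](C)Cc2c(I)c(OC(C)C)cc(OC)c12 | intermediate
13 | methyl 3-methylbut-2-enoate | COC(=O)C=C(C)C | starting material
14 | 1-methoxy-3-methyl-1-(trimethylsilyloxy)buta-1,3-diene | COC(O[Si](C)(C)C)=CC(C)=C | intermediate
15 | 1,4-benzoquinone | O=C1C=CC(=O)C=C1 | starting material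
16 | 5-hydroxy-7-methylnaphthalene-1,4-dione | Cc1cc(O)c2C(=O)C=CC(=O)c2c1 | intermediate
17 | 5-methoxy-7-methylnaphthalene-1,4-dione | COc1cc(C)cc2C(=O)C=CC(=O)c12 | intermediate
18 | 4-hydroxy-5-methoxy-7-methylnaphthalen-1-yl triflate | COc1cc(C)cc2c(OS(=O)(=O)C(F)(F)F)ccc(O)c12 | intermediate
19 | 1,1'-dihydroxy-8,8'-dimethoxy-6,6'-dimethyl-[2,2'-binaphthalene]-4,4'-diyl bis(triflate) | COc1cc(C)cc2c(OS(=O)(=O)C(F)(F)F)cc(-c3cc(OS(=O)(=O)C(F)(F)F)c4cc(C)cc(OC)c4c3O)c(O)c12 | intermediate
20 | 8,8'-dimethoxy-6,6'-dimethyl-[2,2'-binaphthalene]-1,1'-diol | COc1cc(C)cc2ccc(-c3ccc4cc(C)cc(OC)c4c3O)c(O)c12 | intermediate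
21 | mono-(dihydroisoquinolinyl) binaphthol (see step 17) | CC1=N[C@H](C)Cc2c(-c3cc(-c5ccc6cc(C)cc(OC)c6c5O)c(O)c4c(OC)cc(C)cc34)c(OC(C)C)cc(OC)c12 | intermediate
22 | tri-O-isopropyl michellamine F (see step 18) | CC1=N[C@H](C)Cc2c(-c3cc(-c5cc(-c7c(OC(C)C)cc(OC(C)C)c8c7C[C@@H](C)N[C@@H]8C)c6cc(C)cc(OC)c6c5O)c(O)c4c(OC)cc(C)cc34)c(OC(C)C)cc(OC)c12 | intermediate
23 | michellamine F | COc1cc(O)c(-c2cc(-c3cc(-c4c(O)cc(O)c5c4C[C@@H](C)N[C@@H]5C)c4cc(C)cc(OC)c4c3O)c(O)c3c(OC)cc(C)cc23)c2c1C(C)=N[C@H](C)C2 | target

**Totals**
- Total steps: 19.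
- Longest linear sequence: 11 (resorcinol 1 → 2 → 3 → 6 → 7 → 8 → 10 → 11 → 12 → 21 → 22 → 23; steps 1, 2, 4, 5, 6, 8, 9, 10, 17, 18, 19).

**Three steps most likely to fail**
1. Steps 17/18 (SRN1 formation of the hindered axes): the coupling may lose to hydrodeiodination (including intramolecular H-abstraction from the ortho isopropoxy group) or give bis-arylation. Fallback: make the bond intramolecularly by a radical ipso-substitution — tether each 5-iodoisoquinolin-6-ol as a 6-O-sulfonate of the binaphthol-4,4'-disulfonyl chloride and run Bu3SnH/AIBN; 1,5-ipso attack with loss of SO2 gives the same C5–C8' bond and frees the 6-OH.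
2. Step 15 (oxidative homodimerisation of the electron-poor triflyloxynaphthol 18): the oxidation may be sluggish or give C–O coupling. Fallback: form the 6',6'' bond at the quinone level — dimerise quinone 17 with its hydroquinone to the 3,3'-biquinone, then do the reductive triflation and Pd/formate detriflation on the dimer.
3. Step 9 (6-O versus 8-O selectivity on diol 10): the two phenols may not differentiate well. Fallback: differentiate before ring closure through an open-chain ketone — acetylate the N-Boc aminopropyl iodoresorcinol ortho to the chain (Hoesch/Fries), alkylate the free para-OH while the ortho-OH is chelated to the ketone, methylate the chelated OH, then remove Boc so the amine condenses onto the ketone to form the dihydroisoquinoline.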